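**Structural features**

The target is a cis-fused cyclopenta[c]pyran of the iridoid type: a 1H-pyran (ring A: C1, O2, C3, C4, C4a, C7a) and a cyclopentane (ring B: C4a, C5, C6, C7, C7a) that share only the C4a–C7a bond. Ring A carries the C3 of a 4-hydroxy-5-methylcoumarin at C1, an (R)-2-acetoxy-3-methylbutanoyl group at C3 and a methyl group at C4, so C3=C4 is a tetrasubstituted enol ether and at the same time the alkene of an α-alkoxy enone; ring B carries one methyl group at C7. Four ring stereocentres are contiguous, C1–C7a–C7 with C4a next to C7a (1R,4aS,7S,7aR): H4a and H7a are cis, and both the C7 methyl and the C1 aryl group lie on the face of these two hydrogens, the convex face. The fifth centre, C2' (R), is separated from the ring by the C1' ketone. The fragile points are C1 (an acetal-like carbon flanked by O2 and an electron-rich aryl group, able to ionise), the C2' acetate α to a ketone (epimerisable, base-labile, able to migrate to a neighbouring alkoxide) and the acidic enol lactone of the coumarin. The real difficulty is the relative configuration around the ring fusion together with the union of three pieces (aryl, bicycle, acyl side chain) in an order that never exposes acetate, enone and coumarin to hydride or strong base. The key step exploits that C5–C6–C7 is a three-carbon bridge across C4a–C7a: in a pyranone with the enone C4(=O)–C4a=C7a and the anomeric carbon C1, a three-carbon dipole closes ring B, the ketone lands on C4 next to the C3 that must be acylated, and the anomeric ester at C1 first steers the facial selectivity and later serves as leaving group for the coumarin.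

**Logic of the disconnections**

21 to 18 and 20: the C1–aryl bond is cut. C1 is at the acetal oxidation level and is an oxocarbenium synthon, while C3 of 20 is a vinylogous-acid carbon nucleophile. Cutting here last keeps the acidic enol lactone out of every enolate, hydride and sulfonylation step and divides the target into two halves of similar size. The forward step must ionise C1 next to an α-alkoxy enone and an acetate, and the aryl group must enter on the convex face.

20 to 19: the lactone C–O bond and the C2–C3 bond are cut, which removes one carbonyl carbon. This is the standard way to 4-hydroxycoumarins and puts the aryl methyl group at C5 without any regiochemical question. The forward step only needs an enolate acylation followed by lactonisation.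

18 to 17 to 16: the C4–CH3 bond is cut, and the leaving group on C4 is traced back to the enol oxygen of a 1,3-diketone. This turns the tetrasubstituted alkene into carbonyl chemistry. The forward steps must sulfonylate the ring oxygen and not the side-chain oxygen, and the methyl coupling must be neutral enough for acetate, acyloxy ketone and acylal.

16 to 12 and 15: the C3–C1' bond is cut. C3 is α to the C4 ketone and is the enolate carbon; the side chain arrives with C2' and its acetate already in place, so this centre is bought and never made. The forward step demands enolisation toward C3 and not toward the ring-fusion carbon C4a, C- over O-acylation, and an acyl donor that does not lose its α-configuration.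

15 to 13 (through 14): no skeletal bond is cut; the acid is acetylated and activated. The only demand is that the α-C–H is not touched.

12 back to 6 (through 10, 8 and 7; 11 and 9 in passing): no skeletal bond is cut. The C7 methyl is traced to a formyl group and then to the ester, and the saturated C6–C7 bond to the alkene. The reason is that an ester on a cyclopentene is what the annulation delivers, and that the aldehyde is the one oxidation level at which C7 can be equilibrated by a base that the anomeric ester tolerates. The forward steps must spare the pivalate during hydride reduction, rely on the convex formyl isomer being the more stable one, and deoxygenate an aldehyde next to a ketone.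

6 to 4 and 5: the C4a–C5 and C7–C7a bonds are cut. This removes ring B and two stereocentres at once and leaves a six-membered enone and an achiral four-carbon allene; ketone, ester and anomeric ester all sit where the later steps need them. The forward step demands α-regiochemistry of the dipole, approach anti to the C1 ester and survival of an allylic acylal in the presence of a nucleophilic phosphine.

4 to 3 to 2 to 1: the anomeric ester C–O bond is cut, and the pyranone is traced to a furan by oxidative ring expansion. All five ring carbons and the ring oxygen come from a commodity chemical. The price is a resolution, which gives at most half of the material per pass; the cleaved enantiomer returns as racemising 2 and is recycled.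

**Other disconnections considered**

Alternative 1: The pyran oxygen is removed in thought, so ring A becomes a cyclopentenone whose carbonyl carbon C3 is bonded to both C4 and C1. The enyne A1 (aryl alkyne C1≡C7a, E-alkene C4a=C4, tether C7–C6–C5 carrying the methyl) would be cyclised with Co2(CO)8 to the bicyclooctenone A2, forming C4a–C7a, C3–C4 and C1–C3. A Baeyer–Villiger oxidation would then have to insert O2 between C1 and C3.
- In favour: one step builds ring B and the whole carbon frame of ring A. The C1–aryl bond is made beforehand by a simple alkyne–aryl coupling, so no anomeric substitution is needed. The only stereocentre to be bought is C7.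
- Against: an internal alkene and an aryl alkyne are both reluctant Pauson–Khand partners. In the oxygen insertion the secondary alkyl carbon C4 is expected to migrate in preference to the vinylic C1, which would place the oxygen on the wrong side. After insertion C3 would be a lactone carbonyl and C1=C7a an enol ether double bond, so C3 still has to become the acyl-bearing enol ether carbon. A syn reduction of C1=C7a would give H1 cis to H7a, the wrong C1 epimer. The side chain with C2' is still missing.
- Comparison, structure: A2 holds more of the final carbon skeleton than 6, the aryl group included; here the alternative is the better.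
- Comparison, mechanism: the chosen annulation places the ketone, the ester and the leaving group where the next steps need them, whereas A2 needs an oxygen insertion of doubtful regiochemistry and a correction at C1.
- Comparison, step economy: A2 and 6 would be reached in a similar number of steps, an equal point, but the way from A2 to the target is judged longer and less certain.

Alternative 2: The cut is C4–C4a and O2–C1. Under secondary-amine catalysis the enal A3 would be activated as its iminium ion, the enol carbon of the keto ester A4 would add to C4a, and the enol oxygen would close on C1 to give the lactol A5.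
- In favour: one step from two small pieces gives ring A with the C3=C4 alkene, both methyl groups and a C1 lactol ready for acid-catalysed union with 20. C7 comes from the chiral pool and needs no epimerisation. No redox or protecting-group step is needed.
- Against: A3 is an α-substituted enal, a class that forms iminium ions with secondary amines only reluctantly. C4a must be set relative to a C7 centre on the far side of the α-carbon, and C7a is set by protonation, so the desired isomer results only if it is the thermodynamic one. The C3 substituent of A5 is an ester; turning it into the α-acetoxy ketone needs an α-oxygenated carbanion equivalent or a homologation that has to create C2', which the chosen plan buys with 13.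
- Comparison, step economy: the alternative reaches the dimethylated bicyclic core in far fewer steps and avoids the C7 detour; this is a clear point in its favour.
- Comparison, structure: both plans end with an acetal-level C1 and would share the same final coupling, an equal point.
- Comparison, mechanism: the chosen plan is stronger in stereocontrol and in how the side chain is attached, which is a plain enolate acylation with C2' intact.

Alternative 3: The cut is C1–aryl, C4a–C7a and O2–C1 in one operation. Compound 20 would condense with the aldehyde of the acyclic ene-dione A6; the vinylogous enolate of the alkylidene dione would attack C4a through C7a (5-exo-trig), and the diketone enolate oxygen would add to C1 to give the silyl analogue A7. Desilylation and acetylation would finish.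
- In favour: this is the most convergent plan, with both rings and the aryl bond formed in one flask and all carbons and oxidation levels in place. C7 comes from the chiral pool, and C2' travels as a silyl ether that cannot migrate.
- Against: three new stereocentres (C1, C7a, C4a) must follow from the single C7 methyl through a flexible chain. Alkylidene intermediates of 4-hydroxycoumarins readily take up a second coumarin. The ene-1,2-dione of A6 is a sensitive, strongly electrophilic unit, and A6 itself needs a multistep synthesis.
- Comparison, step economy and convergence: two steps from A7 to the target and one flask for the assembly; on both counts the alternative is the better.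
- Comparison, structure: both plans make the C1–aryl bond with the same polarity, an equal point.
- Comparison, mechanism: the chosen plan wins on predictability, because each stereocentre is set by a separate event of known type and the ring fusion is not left to a cascade.

Key step: step 4

Remark on the descriptors: C1 is S while it carries the pivalate (4 to 18) and R once it carries the aryl group (21). C7a is S in 6 and 7 and R from 8 on. Both changes come from substituent priorities alone: the arrangement in space at C7a is never altered, and at C1 the aryl group takes the position of the pivalate.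

Remark on the design: the C7 equilibration is placed at the aldehyde and not at the ester, because an ester would need alkoxide, which the anomeric ester does not tolerate. The C4 ketone is carried as its alcohol through the hydride step.

Assumption: the lipase chosen in step 3 cleaves the (R)-ester faster; an enzyme of opposite preference would be used in the acylation direction on 2 instead.

Step 1
Reactants: 1 furfuryl alcohol
Product: 2 6-hydroxy-2H-pyran-3(6H)-one (racemic lactol)
Conditions: mCPBA (1.05 equiv), CH2Cl2, 0 °C → rt
Reagents that add atoms: 3-chloroperoxybenzoic acid, OOC(=O)c1cccc(Cl)c1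
Why: Achmatowicz rearrangement: peracid oxidation opens the furan to the cis-enedione, and the hydroxymethyl oxygen closes on the aldehyde to give the pyranone hemiacetal; the lactol centre is racemic and mobile.

Step 2
Reactants: 2 6-hydroxy-2H-pyran-3(6H)-one
Product: 3 rac-6-(pivaloyloxy)-2H-pyran-3(6H)-one
Conditions: PivCl, Et3N, DMAP (cat.), CH2Cl2, −78 °C
Reagents that add atoms: pivaloyl chloride, CC(C)(C)C(=O)Cl
Why: DMAP-catalysed O-acylation of the lactol at low temperature traps the hemiacetal before the base can degrade the enone; the product is racemic.

Step 3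
Reactants: 3 rac-6-(pivaloyloxy)-2H-pyran-3(6H)-one
Product: 4 (S)-6-(pivaloyloxy)-2H-pyran-3(6H)-one
Conditions: Candida rugosa lipase (or the best enzyme of a screen), n-BuOH, hexane, rt, stopped just past half conversion
Reagents that add atoms: none
Why: Lipase-catalysed kinetic resolution by transesterification of the anomeric ester: the (R)-ester should be deacylated to 2, which racemises by ring opening and is returned to step 2, while the (S)-ester is recovered enantioenriched.

Step 4
Reactants: 4 (S)-6-(pivaloyloxy)-2H-pyran-3(6H)-one, 5 ethyl buta-2,3-dienoate
Product: 6 ethyl (1S,4aS,7aS)-4-oxo-1-(pivaloyloxy)-1,3,4,4a,5,7a-hexahydrocyclopenta[c]pyran-7-carboxylate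
Conditions: PPh3 (10 mol %), toluene, 110 °C, slow addition of 5
Reagents that add atoms: none
Why: PPh3 adds to the central carbon of 5 and gives a phosphonium dienolate that acts as a three-carbon 1,3-dipole. Its ester-bearing α-carbon adds to the enone β-carbon of 4 (the future C7a) and forms C7–C7a; the enolate carbon so produced (the future C4a) closes on the CH2 terminus of the vinylphosphonium and forms C4a–C5, after which a proton shift and loss of PPh3 leave C6=C7 conjugated with the ester and return the catalyst. The closest known reaction type is the phosphine-catalysed (3+2) annulation of allenoates with electron-poor alkenes, which is established for cyclic enones and for anomerically substituted pyranones. Ring B is closed by a formally 5-endo-trig attack of the enolate on the vinylphosphonium, better viewed as the second bond of an asynchronous (3+2) cycloaddition across C4a=C7a. C7a is set by approach of the dipole anti to the pseudoaxial pivalate on the neighbouring C1. C4a follows from C7a, because the three-carbon unit can bridge the two enone carbons only on one face, so the ring fusion is cis. The step needs α- and not γ-regiochemistry of the dipole, which enone acceptors and the unsubstituted allenoate favour, and it needs the allylic acylal to survive the phosphine, which the hindered pivalate should secure.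

Step 5
Reactants: 6 ethyl (1S,4aS,7aS)-4-oxo-1-(pivaloyloxy)-1,3,4,4a,5,7a-hexahydrocyclopenta[c]pyran-7-carboxylate
Product: 7 ethyl (1S,4aS,7R,7aS)-4-oxo-1-(pivaloyloxy)octahydrocyclopenta[c]pyran-7-carboxylate (ester on the concave face, cis to C1)
Conditions: H2 (1 atm), 10% Pd/C, EtOAc, rt
Reagents that add atoms: none
Why: Heterogeneous hydrogenation of the enoate; hydrogen should arrive on the convex face (the face of H4a and H7a) and push the ester to the concave face, a kinetic outcome that step 7 corrects, so any minor C7 epimer converges there; ketone and acylal are inert.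

Step 6
Reactants: 7 ethyl (1S,4aS,7R,7aS)-4-oxo-1-(pivaloyloxy)octahydrocyclopenta[c]pyran-7-carboxylate
Product: 8 (1S,4S,4aS,7R,7aR)-4-hydroxy-7-(hydroxymethyl)octahydrocyclopenta[c]pyran-1-yl pivalate
Conditions: LiBH4 (3 equiv), THF, 0 °C → rt; aq. NH4Cl
Reagents that add atoms: none
Why: Borohydride reduction: LiBH4 reduces ketones and unhindered ethyl esters but attacks the shielded carbonyl of a pivalate only slowly; the C4 carbinol (hydride expected from the convex face) is a temporary centre that step 7 removes.

Step 7
Reactants: 8 (1S,4S,4aS,7R,7aR)-4-hydroxy-7-(hydroxymethyl)octahydrocyclopenta[c]pyran-1-yl pivalate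
Product: 10 (1S,4aS,7S,7aR)-7-formyl-4-oxooctahydrocyclopenta[c]pyran-1-yl pivalate, via concave-face formyl epimer 9 (not isolated)
Conditions: Dess–Martin periodinane (2.5 equiv), NaHCO3, CH2Cl2, 0 °C → rt; aq. Na2S2O3 wash; then DBU (0.2 equiv), CH2Cl2, rt
Reagents that add atoms: none
Why: Dess–Martin oxidation of both alcohols gives keto aldehyde 9, and catalytic DBU then equilibrates the formyl-bearing C7 through the aldehyde enolate; the isomer with the formyl group on the convex face, trans to C1, should prevail because the concave isomer eclipses the C7a–C1 bond.

Step 8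
Reactants: 10 (1S,4aS,7S,7aR)-7-formyl-4-oxooctahydrocyclopenta[c]pyran-1-yl pivalate
Product: 12 (1S,4aS,7S,7aR)-7-methyl-4-oxooctahydrocyclopenta[c]pyran-1-yl pivalate, via tosylhydrazone 11 (not isolated)
Conditions: TsNHNH2 (1.05 equiv), THF, rt; then catecholborane (1.2 equiv), CHCl3, 0 °C; then NaOAc·3H2O, 60 °C
Reagents that add atoms: 4-methylbenzenesulfonohydrazide, Cc1ccc(cc1)S(=O)(=O)NN (its atoms are held only by 11 and leave again within this step)
Why: Caglioti-type deoxygenation: the aldehyde condenses with the hydrazide far faster than the α-branched ketone, catecholborane adds hydride to the C=N bond, and acetate releases sulfinate and N2 from the diazene, which turns CHO into CH3 without touching the C7 centre.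

Step 9
Reactants: 13 (R)-2-hydroxy-3-methylbutanoic acid
Product: 15 (R)-1-(1H-benzotriazol-1-yl)-3-methyl-1-oxobutan-2-yl acetate, via (R)-2-acetoxy-3-methylbutanoic acid 14 (not isolated)
Conditions: AcCl (neat), 40 °C, evaporate; then 1H-benzotriazole (4 equiv), SOCl2 (1 equiv), CH2Cl2, rt
Reagents that add atoms: acetyl chloride, CC(=O)Cl; 1H-benzotriazole, c1ccc2[nH]nnc2c1
Why: O-acetylation of the α-hydroxy acid, then activation of the acid as its N-acylbenzotriazole through the benzotriazole–thionyl chloride adduct; the α-C–H is not touched, and this neutral acyl donor is much less prone to ketene formation than the acid chloride.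

Step 10
Reactants: 12 (1S,4aS,7S,7aR)-7-methyl-4-oxooctahydrocyclopenta[c]pyran-1-yl pivalate, 15 (R)-1-(1H-benzotriazol-1-yl)-3-methyl-1-oxobutan-2-yl acetate
Product: 16 (1S,4aS,7S,7aR)-3-[(R)-2-acetoxy-3-methylbutanoyl]-4-hydroxy-7-methyl-1,4a,5,6,7,7a-hexahydrocyclopenta[c]pyran-1-yl pivalate (ring-enol form of the 1,3-diketone)
Conditions: LiN(SiMe3)2 (2.1 equiv), THF, −78 °C; then 15, −78 → −20 °C; AcOH quench
Reagents that add atoms: none
Why: Crossed Claisen-type C-acylation: kinetic deprotonation should occur at the C3 methylene next to the ring oxygen and not at the ring-fusion methine C4a, and the lithium enolate is acylated on carbon by the N-acylbenzotriazole; the second equivalent of base stores the product as its diketonate, which also shields C2' from enolisation.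

Step 11
Reactants: 16 (1S,4aS,7S,7aR)-3-[(R)-2-acetoxy-3-methylbutanoyl]-4-hydroxy-7-methyl-1,4a,5,6,7,7a-hexahydrocyclopenta[c]pyran-1-yl pivalate
Product: 17 (1S,4aS,7S,7aR)-3-[(R)-2-acetoxy-3-methylbutanoyl]-7-methyl-4-(trifluoromethylsulfonyloxy)-1,4a,5,6,7,7a-hexahydrocyclopenta[c]pyran-1-yl pivalate
Conditions: Tf2O, i-Pr2NEt, CH2Cl2, −78 °C
Reagents that add atoms: trifluoromethanesulfonic anhydride, O=S(=O)(OS(=O)(=O)C(F)(F)F)C(F)(F)F
Why: O-sulfonylation of the 1,3-diketone: six-membered 2-acyl ketones enolise into the ring and are triflated on the ring oxygen, and here the side-chain oxygen is in addition shielded by the branched acetoxy-bearing carbon and inductively deactivated.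

Step 12
Reactants: 17 (1S,4aS,7S,7aR)-3-[(R)-2-acetoxy-3-methylbutanoyl]-7-methyl-4-(trifluoromethylsulfonyloxy)-1,4a,5,6,7,7a-hexahydrocyclopenta[c]pyran-1-yl pivalate
Product: 18 (1S,4aS,7S,7aR)-3-[(R)-2-acetoxy-3-methylbutanoyl]-4,7-dimethyl-1,4a,5,6,7,7a-hexahydrocyclopenta[c]pyran-1-yl pivalate
Conditions: Me4Sn, Pd(PPh3)4 (5 mol %), LiCl, THF, 65 °C
Reagents that add atoms: tetramethylstannane, C[Sn](C)(C)C
Why: Stille coupling: zerovalent palladium inserts into the electron-poor vinyl triflate, methyl is transferred from tin with chloride assistance, and reductive elimination gives the β-methyl enone; the neutral conditions leave acetate, acyloxy ketone and acylal alone, and the ring fixes the alkene geometry.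

Step 13
Reactants: 19 2'-hydroxy-6'-methylacetophenone
Product: 20 4-hydroxy-5-methylcoumarin
Conditions: NaH (3 equiv), (EtO)2CO, toluene, 110 °C; then aq. HCl
Reagents that add atoms: diethyl carbonate, CCOC(=O)OCC
Why: Claisen condensation of the ketone enolate with the carbonate and lactonisation onto the phenoxide, the standard way to 4-hydroxycoumarins.

Step 14
Reactants: 18 (1S,4aS,7S,7aR)-3-[(R)-2-acetoxy-3-methylbutanoyl]-4,7-dimethyl-1,4a,5,6,7,7a-hexahydrocyclopenta[c]pyran-1-yl pivalate, 20 4-hydroxy-5-methylcoumarin
Product: 21 (R)-1-[(1R,4aS,7S,7aR)-1-(4-hydroxy-5-methyl-2-oxo-2H-chromen-3-yl)-4,7-dimethyl-1,4a,5,6,7,7a-hexahydrocyclopenta[c]pyran-3-yl]-3-methyl-1-oxobutan-2-yl acetate (target CNP0139732.2)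
Conditions: BF3·OEt2 (0.3 equiv), MeCN–CH2Cl2, −30 → 0 °C
Reagents that add atoms: none
Why: Friedel–Crafts-type C-glycosylation: the Lewis acid ionises the anomeric pivalate to the ring oxocarbenium ion, which the nucleophilic C3 of the 4-hydroxycoumarin attacks on the convex face, anti to the C7a–C7 bond, so that the aryl group takes the place of the pivalate cis to H7a (1R); an O-linked acetal, if formed first, should re-ionise and end as the C-linked product.

**Compound list**

1 | furfuryl alcohol | OCc1ccco1 | starting material
2 | 6-hydroxy-2H-pyran-3(6H)-one (racemic) | O=C1COC(O)C=C1 | intermediate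
3 | rac-6-(pivaloyloxy)-2H-pyran-3(6H)-one | O=C1COC(OC(=O)C(C)(C)C)C=C1 | intermediate
4 | (S)-6-(pivaloyloxy)-2H-pyran-3(6H)-one | O=C1CO[C@@H](OC(=O)C(C)(C)C)C=C1 | intermediate
5 | ethyl buta-2,3-dienoate | C=C=CC(=O)OCC | starting material
6 | ethyl (1S,4aS,7aS)-4-oxo-1-(pivaloyloxy)-1,3,4,4a,5,7a-hexahydrocyclopenta[c]pyran-7-carboxylate (cis-fused, pivalate trans to C7) | C1C(=O)[C@H]2CC=C(C(=O)OCC)[C@H]2[C@H](OC(=O)C(C)(C)C)O1 | intermediate
7 | ethyl (1S,4aS,7R,7aS)-4-oxo-1-(pivaloyloxy)octahydrocyclopenta[c]pyran-7-carboxylate (ester cis to C1) | C1C(=O)[C@H]2CC[C@@H](C(=O)OCC)[C@H]2[C@H](OC(=O)C(C)(C)C)O1 | intermediate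
8 | (1S,4S,4aS,7R,7aR)-4-hydroxy-7-(hydroxymethyl)octahydrocyclopenta[c]pyran-1-yl pivalate (expected major C4 epimer) | C1[C@@H](O)[C@H]2CC[C@@H](CO)[C@H]2[C@H](OC(=O)C(C)(C)C)O1 | intermediate
9 | (1S,4aS,7R,7aR)-7-formyl-4-oxooctahydrocyclopenta[c]pyran-1-yl pivalate (formyl cis to C1) | C1C(=O)[C@H]2CC[C@@H](C=O)[C@H]2[C@H](OC(=O)C(C)(C)C)O1 | intermediate
10 | (1S,4aS,7S,7aR)-7-formyl-4-oxooctahydrocyclopenta[c]pyran-1-yl pivalate (formyl trans to C1) | C1C(=O)[C@H]2CC[C@H](C=O)[C@H]2[C@H](OC(=O)C(C)(C)C)O1 | intermediate
11 | (E)-tosylhydrazone of 10 | C1C(=O)[C@H]2CC[C@H](/C=N/NS(=O)(=O)c3ccc(C)cc3)[C@H]2[C@H](OC(=O)C(C)(C)C)O1 | intermediate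
12 | (1S,4aS,7S,7aR)-7-methyl-4-oxooctahydrocyclopenta[c]pyran-1-yl pivalate | C1C(=O)[C@H]2CC[C@H](C)[C@H]2[C@H](OC(=O)C(C)(C)C)O1 | intermediate
13 | (R)-2-hydroxy-3-methylbutanoic acid | CC(C)[C@@H](O)C(=O)O | starting material
14 | (R)-2-acetoxy-3-methylbutanoic acid | CC(C)[C@@H](OC(C)=O)C(=O)O | intermediate
15 | (R)-1-(1H-benzotriazol-1-yl)-3-methyl-1-oxobutan-2-yl acetate | CC(C)[C@@H](OC(C)=O)C(=O)n1nnc2ccccc12 | intermediate
16 | (1S,4aS,7S,7aR)-3-[(R)-2-acetoxy-3-methylbutanoyl]-4-hydroxy-7-methyl-1,4a,5,6,7,7a-hexahydrocyclopenta[c]pyran-1-yl pivalate | CC(=O)O[C@@H](C(=O)C1=C(O)[C@H]2CC[C@H](C)[C@H]2[C@H](OC(=O)C(C)(C)C)O1)C(C)C | intermediate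
17 | (1S,4aS,7S,7aR)-3-[(R)-2-acetoxy-3-methylbutanoyl]-7-methyl-4-(trifluoromethylsulfonyloxy)-1,4a,5,6,7,7a-hexahydrocyclopenta[c]pyran-1-yl pivalate | CC(=O)O[C@@H](C(=O)C1=C(OS(=O)(=O)C(F)(F)F)[C@H]2CC[C@H](C)[C@H]2[C@H](OC(=O)C(C)(C)C)O1)C(C)C | intermediate
18 | (1S,4aS,7S,7aR)-3-[(R)-2-acetoxy-3-methylbutanoyl]-4,7-dimethyl-1,4a,5,6,7,7a-hexahydrocyclopenta[c]pyran-1-yl pivalate | CC(=O)O[C@@H](C(=O)C1=C(C)[C@H]2CC[C@H](C)[C@H]2[C@H](OC(=O)C(C)(C)C)O1)C(C)C | intermediate
19 | 2'-hydroxy-6'-methylacetophenone | CC(=O)c1c(C)cccc1O | starting material
20 | 4-hydroxy-5-methylcoumarin | Cc1cccc2oc(=O)cc(O)c12 | intermediate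
21 | (R)-1-[(1R,4aS,7S,7aR)-1-(4-hydroxy-5-methyl-2-oxo-2H-chromen-3-yl)-4,7-dimethyl-1,4a,5,6,7,7a-hexahydrocyclopenta[c]pyran-3-yl]-3-methyl-1-oxobutan-2-yl acetate | CC(=O)O[C@@H](C(=O)C1=C(C)[C@H]2CC[C@H](C)[C@H]2[C@H](c2c(O)c3c(C)cccc3oc2=O)O1)C(C)C | target

Total step count: 14 steps. Longest linear sequence: 12 steps (steps 1 to 8, 10, 11, 12 and 14, from 1).

**Steps least certain to work**

Step 4 (key step). The dipole may add through its γ-carbon and give the regioisomeric cyclopentene, the allenoate may oligomerise, or the phosphine may displace the allylic anomeric ester. The fallback sets out from 4 and returns at 6. Conjugate addition of the organocopper reagent Li[Cu(C(=CH2)CO2Et)2] to 4 anti to the pivalate, with trapping of the enolate at the future C4a by allyl iodide, should give ethyl 2-[4-allyl-5-oxo-2-(pivaloyloxy)tetrahydro-2H-pyran-3-yl]acrylate F1 (all-trans). Ring-closing metathesis (second-generation Hoveyda–Grubbs catalyst, CH2Cl2, 40 °C) would close C6=C7 to the trans-fused C4a epimer of 6 F2, and catalytic DBU would equilibrate the ketone α-carbon to the less strained cis-fused 6. This replaces the dipole by two separate C–C bond formations and an olefin metathesis.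

Step 6. Hydride or the alkoxyborohydrides formed during the reduction may cleave the anomeric pivalate, or the acyl group may move to a new alkoxide. The fallback sets out from 7 and returns at 8. Me3SnOH (1,2-dichloroethane, 70 °C) would hydrolyse the ethyl ester to (1S,4aS,7R,7aS)-4-oxo-1-(pivaloyloxy)octahydrocyclopenta[c]pyran-7-carboxylic acid F3, and BH3·SMe2 (THF, 0 °C) would then reduce acid and ketone to 8 by electrophilic hydride, which does not attack the pivalate.

Step 8. Catecholborane may also reduce the activated α-alkoxy ketone, or the hydrazide may condense at C4 as well. The fallback sets out from 10 and returns at 12. NaBH4 (EtOH–CH2Cl2, −78 °C) should reduce only the aldehyde to (1S,4aS,7S,7aR)-7-(hydroxymethyl)-4-oxooctahydrocyclopenta[c]pyran-1-yl pivalate F4; I2, PPh3 and imidazole would give (1S,4aS,7S,7aS)-7-(iodomethyl)-4-oxooctahydrocyclopenta[c]pyran-1-yl pivalate F5; radical deiodination (Bu3SnH, AIBN, toluene, 80 °C) would give 12.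

Step 10. The enolate may be acylated on oxygen or twice, it may form partly at C4a, or the acyl donor may be enolised by the excess base, with loss of the C2' configuration. The fallback sets out from 14 (with 12 as partner) and returns at 16. Oxalyl chloride would give (R)-2-acetoxy-3-methylbutanoyl chloride F6, and Rosenmund reduction (H2, Pd/BaSO4, 2,6-lutidine) would give (R)-2-acetoxy-3-methylbutanal F7. Aldol addition of the lithium enolate of 12 to it at −78 °C, with an acidic quench at that temperature to keep the acetate from migrating, would give (1S,4aS,7S,7aR)-3-[(2R)-2-acetoxy-1-hydroxy-3-methylbutyl]-7-methyl-4-oxooctahydrocyclopenta[c]pyran-1-yl pivalate F8, and Dess–Martin oxidation would give 16. The carbon–carbon bond is then made at the aldehyde level, where O-acylation cannot occur.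

Step 14. Ionisation of the acylal next to the electron-poor enol ether may be sluggish, the coumarin may react through oxygen and stay there, or the oxocarbenium ion may lose a proton at C7a and erode the ring-fusion configuration. The fallback sets out from 18 and returns at 21. Mild acid hydrolysis (aq. HCl, THF, rt) would give the lactol (R)-1-[(1R,4aS,7S,7aR)-1-hydroxy-4,7-dimethyl-1,4a,5,6,7,7a-hexahydrocyclopenta[c]pyran-3-yl]-3-methyl-1-oxobutan-2-yl acetate F9. Its ring-opened aldehyde tautomer would be condensed with 20 under ethylenediammonium diacetate catalysis (Knoevenagel), and the enol oxygen of the side-chain diketone would close onto the alkylidene dione (oxa-Michael) to give 21 under thermodynamic control at C1.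

**Further compounds**

F1 | step 4 | ethyl 2-[4-allyl-5-oxo-2-(pivaloyloxy)tetrahydro-2H-pyran-3-yl]acrylate (2,3-trans, 3,4-trans, absolute configuration from 4) | C1C(=O)[C@H](CC=C)[C@@H](C(=C)C(=O)OCC)[C@H](OC(=O)C(C)(C)C)O1
F2 | step 4 | trans-fused C4a epimer of 6 | C1C(=O)[C@@H]2CC=C(C(=O)OCC)[C@H]2[C@H](OC(=O)C(C)(C)C)O1
F3 | step 6 | (1S,4aS,7R,7aS)-4-oxo-1-(pivaloyloxy)octahydrocyclopenta[c]pyran-7-carboxylic acid | C1C(=O)[C@H]2CC[C@@H](C(=O)O)[C@H]2[C@H](OC(=O)C(C)(C)C)O1
F4 | step 8 | (1S,4aS,7S,7aR)-7-(hydroxymethyl)-4-oxooctahydrocyclopenta[c]pyran-1-yl pivalate | C1C(=O)[C@H]2CC[C@H](CO)[C@H]2[C@H](OC(=O)C(C)(C)C)O1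
F5 | step 8 | (1S,4aS,7S,7aS)-7-(iodomethyl)-4-oxooctahydrocyclopenta[c]pyran-1-yl pivalate | C1C(=O)[C@H]2CC[C@H](CI)[C@H]2[C@H](OC(=O)C(C)(C)C)O1
F6 | step 10 | (R)-2-acetoxy-3-methylbutanoyl chloride | CC(C)[C@@H](OC(C)=O)C(Cl)=O
F7 | step 10 | (R)-2-acetoxy-3-methylbutanal | CC(C)[C@@H](OC(C)=O)C=O
F8 | step 10 | (1S,4aS,7S,7aR)-3-[(2R)-2-acetoxy-1-hydroxy-3-methylbutyl]-7-methyl-4-oxooctahydrocyclopenta[c]pyran-1-yl pivalate (mixture at C3 and at the carbinol carbon) | CC(=O)O[C@@H](C(O)C1C(=O)[C@H]2CC[C@H](C)[C@H]2[C@H](OC(=O)C(C)(C)C)O1)C(C)C
F9 | step 14 | (R)-1-[(1R,4aS,7S,7aR)-1-hydroxy-4,7-dimethyl-1,4a,5,6,7,7a-hexahydrocyclopenta[c]pyran-3-yl]-3-methyl-1-oxobutan-2-yl acetate (lactol; the anomers interconvert) | CC(=O)O[C@@H](C(=O)C1=C(C)[C@H]2CC[C@H](C)[C@H]2[C@H](O)O1)C(C)C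
A1 | alternative 1 | 4-(methoxymethoxy)-5-methyl-3-[(3S,6E)-3-methyloct-6-en-1-yn-1-yl]-2H-chromen-2-one | C/C=C/CC[C@H](C)C#Cc1c(OCOC)c2c(C)cccc2oc1=O
A2 | alternative 1 | 2-[4-(methoxymethoxy)-5-methyl-2-oxochromen-3-yl]-4,8-dimethylbicyclo[3.3.0]oct-1-en-3-one (ring-fusion hydrogen and both methyls on the convex face) | O=C1[C@H](C)[C@H]2CC[C@H](C)C2=C1c1c(OCOC)c2c(C)cccc2oc1=O
A3 | alternative 2 | (S)-5-methylcyclopent-1-ene-1-carbaldehyde | C1=C(C=O)[C@@H](C)CC1
A4 | alternative 2 | methyl 2-oxobutanoate | CCC(=O)C(=O)OC
A5 | alternative 2 | methyl 1-hydroxy-4,7-dimethyl-1,4a,5,6,7,7a-hexahydrocyclopenta[c]pyran-3-carboxylate (cis-fused, lactol anomers interconvert) | COC(=O)C1=C(C)[C@H]2CC[C@H](C)[C@H]2[C@H](O)O1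
A6 | alternative 3 | (3S,6E,10R)-10-(tert-butyldimethylsilyloxy)-3,7,11-trimethyl-8,9-dioxododec-6-enal | O=CC[C@@H](C)CC/C=C(\C)C(=O)C(=O)[C@H](O[Si](C)(C)C(C)(C)C)C(C)C
A7 | alternative 3 | O-tert-butyldimethylsilyl analogue of 21 (silyl in place of acetyl at C2') | CC(C)(C)[Si](C)(C)O[C@@H](C(=O)C1=C(C)[C@H]2CC[C@H](C)[C@H]2[C@H](c2c(O)c3c(C)cccc3oc2=O)O1)C(C)C
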